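## Retrosynthetic overview

- **Feature:** C4 of the tetrahydropyran is bonded to C3' of the acetophenone ring, the arene carbon between the oxygens on C2' and C4', and C4 stands 1,3 to the oxygen-bearing C2. A C–aryl bond ortho to a phenol oxygen and 1,3 to an acetal-level carbon is what an aromatic Claisen shift of an O2'–C2 aryl acetal across C3=C4 leaves behind.
- **Disconnections (backwards):** enone C=C by aldol condensation of the aryl methyl ketone; C2–aryl by axial arylzinc capture of the C2 oxocarbenium ion; C4–C3' by the [3,3] shift; O2'–C2 by palladium-catalysed decarboxylative O-glycosylation of a cis glycal carbonate; pyran ring by an enantioselective hetero-Diels–Alder reaction.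
- **Ring order:** the pyran ring is made first, the acetophenone ring is attached to C2 through oxygen and then moved to C4, the 4-oxyphenyl ring is attached at C2, and the cinnamoyl arm is completed last.
- **Stereochemistry:** C6 from the catalyst; C4 by relay (Luche reduction, net retention at palladium, suprafacial shift); C2 by axial attack trans to both other substituents.

Key step: step 8

Remark: TBS = tert-butyldimethylsilyl. In the discussion the pyran carries the numbering of the target (O1, C2 aryl/acetal carbon, C3, C4 arene-bearing, C5, C6 chain-bearing) and the acetophenone ring is C1' (acyl), C2' (OH), C3', C4' (O), C5', C6' (OMe); names in the compound list use the IUPAC locants of each compound.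

Assumption: (R)-BINOL is taken to give (S)-6, by analogy with the facial sense of BINOL–titanium allylation of aliphatic aldehydes; the sense is to be confirmed on the first batch and (S)-BINOL used if it proves opposite.

## Route

Step 1
Reactants: 1 methyl 3-(4-hydroxyphenyl)propanoate
Product: 2 methyl 3-[4-(TBSO)phenyl]propanoate
Conditions: TBSCl, imidazole, DMF, rt
Reagents that add atoms: tert-butyldimethylsilyl chloride, CC(C)(C)[Si](C)(C)Cl
Why: Silyl ether formation on the phenol with TBSCl and imidazole is routine and leaves the ester untouched.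

Step 2
Reactants: 2 methyl 3-[4-(TBSO)phenyl]propanoate
Product: 3 3-[4-(TBSO)phenyl]propanal
Conditions: iBu2AlH (1.05 equiv), CH2Cl2, −78 °C; aq. potassium sodium tartrate
Reagents that add atoms: none
Why: Half-reduction of the ester by iBu2AlH at low temperature should stop at the aluminium hemiacetal, which releases the aldehyde on work-up, while the aryl silyl ether is inert.

Step 3
Reactants: 3 3-[4-(TBSO)phenyl]propanal; 4 Danishefsky diene
Product: 6 (S)-2-{2-[4-(TBSO)phenyl]ethyl}-2,3-dihydro-4H-pyran-4-one, via Mukaiyama aldol adduct 5 (not isolated)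
Conditions: (R)-BINOL (20 mol%), Ti(OiPr)4 (10 mol%), 4 Å molecular sieves, Et2O, −20 °C; then CF3CO2H, CH2Cl2, 0 °C
Reagents that add atoms: none
Why: This is a BINOL–titanium catalysed enantioselective hetero-Diels–Alder reaction that runs as a Mukaiyama aldol addition of the diene terminus to the titanium-bound aldehyde followed by acid-induced ring closure with loss of methanol; the chiral titanate shields one aldehyde face and so should set C6 as (S).

Step 4
Reactants: 6 (S)-2-{2-[4-(TBSO)phenyl]ethyl}-2,3-dihydro-4H-pyran-4-one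
Product: 7 (2S,4R)-2-{2-[4-(TBSO)phenyl]ethyl}-3,4-dihydro-2H-pyran-4-ol (cis)
Conditions: NaBH4, CeCl3·7H2O, MeOH, −78 to −40 °C
Reagents that add atoms: none
Why: Luche 1,2-reduction of the vinylogous ester should deliver hydride along the axial trajectory of the half-chair, so that the new C4–O bond is pseudoequatorial and cis to the C6 chain.

Step 5
Reactants: 7 (2S,4R)-2-{2-[4-(TBSO)phenyl]ethyl}-3,4-dihydro-2H-pyran-4-ol
Product: 8 tert-butyl (2S,4R)-2-{2-[4-(TBSO)phenyl]ethyl}-3,4-dihydro-2H-pyran-4-yl carbonate (cis)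
Conditions: Boc2O, DMAP (10 mol%), Et3N, CH2Cl2, 0 °C to rt
Reagents that add atoms: di-tert-butyl dicarbonate, CC(C)(C)OC(=O)OC(=O)OC(C)(C)C
Why: DMAP-catalysed carbonate formation proceeds in a basic medium that spares the acid-labile glycal-type allylic alcohol and does not touch the C4 configuration.

Step 6
Reactants: 9 2',4'-dihydroxy-6'-methoxyacetophenone
Product: 10 4'-(TBSO)-2'-hydroxy-6'-methoxyacetophenone
Conditions: TBSCl (1.05 equiv), imidazole, CH2Cl2/DMF, 0 °C
Reagents that add atoms: tert-butyldimethylsilyl chloride, CC(C)(C)[Si](C)(C)Cl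
Why: Selective silyl ether formation is expected at the 4'-phenol because the 2'-phenol is hydrogen-bonded to the ketone and far less nucleophilic.

Step 7
Reactants: 8 tert-butyl (2S,4R)-2-{2-[4-(TBSO)phenyl]ethyl}-3,4-dihydro-2H-pyran-4-yl carbonate; 10 4'-(TBSO)-2'-hydroxy-6'-methoxyacetophenone
Product: 11 1-[2-({(2R,6S)-6-{2-[4-(TBSO)phenyl]ethyl}-5,6-dihydro-2H-pyran-2-yl}oxy)-4-(TBSO)-6-methoxyphenyl]ethanone (cis aryl pseudoglycoside)
Conditions: Pd2(dba)3 (2.5 mol%), 1,4-bis(diphenylphosphino)butane (6 mol%), CH2Cl2, rt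
Reagents that add atoms: none
Why: In this decarboxylative Tsuji–Trost O-glycosylation, zerovalent palladium ionises the carbonate with inversion, the tert-butoxide left after loss of CO2 deprotonates 10, and the soft phenoxide attacks the allyl terminus next to the ring oxygen anti to palladium, so the aryloxy group should arrive on the face the carbonate left (net retention, 2,6-cis).

Step 8
Reactants: 11 1-[2-({(2R,6S)-6-{2-[4-(TBSO)phenyl]ethyl}-5,6-dihydro-2H-pyran-2-yl}oxy)-4-(TBSO)-6-methoxyphenyl]ethanone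
Product: 13 1-[3-((2S,4R)-2-{2-[4-(TBSO)phenyl]ethyl}-3,4-dihydro-2H-pyran-4-yl)-4-(TBSO)-2-hydroxy-6-methoxyphenyl]ethanone, via ortho-dienone 12 (not isolated)
Conditions: PhNEt2 (degassed), 180 °C, sealed tube, Ar; amine removed in vacuo (no acid wash)
Reagents that add atoms: none
Why: On heating, 11 should reach the conformer in which the C2–O2' bond is pseudoaxial and aligned with the C3=C4 π system, and a concerted suprafacial [3,3] shift then breaks O2'–C2 while C3' bonds to C4 on the same face, giving ortho-dienone 12, which enolises at once to the phenol hydrogen-bonded to the acetyl group. The closest known reactions are the thermal aromatic Claisen rearrangements of aryl cyclohex-2-enyl ethers and of aryl 2,3-unsaturated pyranosides to C-aryl glycals, and the acetal character of the breaking bond should lower the barrier relative to a plain allyl aryl ether. No ring is closed: the alkene moves from C3=C4 to C2=C3 and the 2'-phenol is released. The new stereocentre C4 is fixed by the configuration of the acetal carbon C2 (itself relayed from C6 through the Luche reduction and the double inversion at palladium), so the arene should end up cis to the C6 chain, (4R). The step needs ortho regioselectivity, secured because C3' is the only ortho carbon that carries hydrogen (C1' bears the acetyl group), and facial fidelity, secured by a non-polar basic amine medium free of Lewis or protic acid so that ionisation to a phenoxide/allyl-oxocarbenium pair is not favoured.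

Step 9
Reactants: 14 (4-bromophenoxy)(tert-butyl)dimethylsilane
Product: 16 4-(TBSO)phenylzinc bromide (THF solution), via aryllithium 15 (not isolated)
Conditions: n-BuLi, THF, −78 °C; then ZnBr2 (THF), −78 to 0 °C
Reagents that add atoms: zinc bromide, Br[Zn]Br
Why: Bromine–lithium exchange followed by transmetalation to zinc gives an aryl nucleophile that tolerates the ketone of the coupling partner.

Step 10
Reactants: 13 1-[3-((2S,4R)-2-{2-[4-(TBSO)phenyl]ethyl}-3,4-dihydro-2H-pyran-4-yl)-4-(TBSO)-2-hydroxy-6-methoxyphenyl]ethanone; 16 4-(TBSO)phenylzinc bromide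
Product: 18 1-[3-((2R,4R,6S)-2-[4-(TBSO)phenyl]-6-{2-[4-(TBSO)phenyl]ethyl}tetrahydro-2H-pyran-4-yl)-4-(TBSO)-2-hydroxy-6-methoxyphenyl]ethanone, via 2-chlorotetrahydropyran 17 (not isolated)
Conditions: HCl (1 M in Et2O, 1.05 equiv), CH2Cl2, −78 to −40 °C; then 16 (3.5 equiv, THF), −40 °C to rt
Reagents that add atoms: none
Why: Markovnikov addition of HCl to the enol ether gives the 2-chlorotetrahydropyran, which ionises to the C2 oxocarbenium ion and is captured by the arylzinc (C-arylation of a glycosyl-type halide with an arylzinc reagent) along the axial trajectory of the half-chair that keeps the C4 arene and the C6 chain pseudoequatorial, so the new aryl group should be trans to both; the arylzinc does not add to the ketone, one equivalent is spent on the phenol proton, and the 4,6-cis arrangement disfavours closure of that phenol onto C2.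

Step 11
Reactants: 18 1-[3-((2R,4R,6S)-2-[4-(TBSO)phenyl]-6-{2-[4-(TBSO)phenyl]ethyl}tetrahydro-2H-pyran-4-yl)-4-(TBSO)-2-hydroxy-6-methoxyphenyl]ethanone; 19 4-(TBSO)benzaldehyde
Product: 20 3-hydroxy-1-[3-((2R,4R,6S)-2-[4-(TBSO)phenyl]-6-{2-[4-(TBSO)phenyl]ethyl}tetrahydro-2H-pyran-4-yl)-4-(TBSO)-2-hydroxy-6-methoxyphenyl]-3-[4-(TBSO)phenyl]propan-1-one (both carbinol epimers)
Conditions: LiN(SiMe3)2 (2.3 equiv), THF, −78 °C; then 19 (1.3 equiv), −78 to −40 °C; pH 7 Na2HPO4/NaH2PO4 buffer
Reagents that add atoms: none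
Why: Directed aldol addition of the lithium enolate (formed after the phenoxide, as the dianion) to a non-enolisable aldehyde; the new carbinol centre is uncontrolled and is removed in the next step.

Step 12
Reactants: 20 3-hydroxy-1-[3-((2R,4R,6S)-2-[4-(TBSO)phenyl]-6-{2-[4-(TBSO)phenyl]ethyl}tetrahydro-2H-pyran-4-yl)-4-(TBSO)-2-hydroxy-6-methoxyphenyl]-3-[4-(TBSO)phenyl]propan-1-one
Product: 22 (E)-1-[3-((2R,4R,6S)-2-[4-(TBSO)phenyl]-6-{2-[4-(TBSO)phenyl]ethyl}tetrahydro-2H-pyran-4-yl)-4-(TBSO)-2-hydroxy-6-methoxyphenyl]-3-[4-(TBSO)phenyl]prop-2-en-1-one, via β-mesylate 21 (not isolated)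
Conditions: MsCl (1.2 equiv), Et3N (5 equiv), CH2Cl2, −20 °C to rt
Reagents that add atoms: none
Why: Mesylation of the secondary benzylic alcohol and E1cB elimination by the amine should give the conjugated E-enone, while the 2'-phenol, chelated to the ketone and flanked on both sides, is expected to react far more slowly with the sulfonylating agent.

Step 13
Reactants: 22 (E)-1-[3-((2R,4R,6S)-2-[4-(TBSO)phenyl]-6-{2-[4-(TBSO)phenyl]ethyl}tetrahydro-2H-pyran-4-yl)-4-(TBSO)-2-hydroxy-6-methoxyphenyl]-3-[4-(TBSO)phenyl]prop-2-en-1-one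
Product: 23 CNP0215517.2, (E)-1-[2,4-dihydroxy-3-((2R,4R,6S)-2-(4-hydroxyphenyl)-6-[2-(4-hydroxyphenyl)ethyl]tetrahydro-2H-pyran-4-yl)-6-methoxyphenyl]-3-(4-hydroxyphenyl)prop-2-en-1-one
Conditions: Bu4NF/AcOH (1:1, 6 equiv), THF, 0 °C
Reagents that add atoms: none
Why: Fluoride cleavage of the four aryl silyl ethers, with acetic acid buffering the phenoxides so that oxa-Michael closure to the flavanone is suppressed and no strong acid reaches the benzylic C2 ether or the C4–arene bond.

## Compound list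

1 | methyl 3-(4-hydroxyphenyl)propanoate | COC(=O)CCc1ccc(O)cc1 | starting material
2 | methyl 3-[4-(TBSO)phenyl]propanoate | COC(=O)CCc1ccc(O[Si](C)(C)C(C)(C)C)cc1 | intermediate
3 | 3-[4-(TBSO)phenyl]propanal | O=CCCc1ccc(O[Si](C)(C)C(C)(C)C)cc1 | intermediate
4 | Danishefsky diene, (E)-1-methoxy-3-(trimethylsilyloxy)buta-1,3-diene | CO/C=C/C(=C)O[Si](C)(C)C | starting material
5 | (S,E)-1-methoxy-7-[4-(TBSO)phenyl]-5-(trimethylsilyloxy)hept-1-en-3-one (Mukaiyama aldol adduct) | CO/C=C/C(=O)C[C@H](CCc1ccc(O[Si](C)(C)C(C)(C)C)cc1)O[Si](C)(C)C | intermediate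
6 | (S)-2-{2-[4-(TBSO)phenyl]ethyl}-2,3-dihydro-4H-pyran-4-one | O=C1C[C@H](CCc2ccc(O[Si](C)(C)C(C)(C)C)cc2)OC=C1 | intermediate
7 | (2S,4R)-2-{2-[4-(TBSO)phenyl]ethyl}-3,4-dihydro-2H-pyran-4-ol (cis) | O[C@@H]1C[C@H](CCc2ccc(O[Si](C)(C)C(C)(C)C)cc2)OC=C1 | intermediate
8 | tert-butyl (2S,4R)-2-{2-[4-(TBSO)phenyl]ethyl}-3,4-dihydro-2H-pyran-4-yl carbonate (cis) | CC(C)(C)OC(=O)O[C@@H]1C[C@H](CCc2ccc(O[Si](C)(C)C(C)(C)C)cc2)OC=C1 | intermediate
9 | 2',4'-dihydroxy-6'-methoxyacetophenone | COc1cc(O)cc(O)c1C(C)=O | starting material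
10 | 4'-(TBSO)-2'-hydroxy-6'-methoxyacetophenone | COc1cc(O[Si](C)(C)C(C)(C)C)cc(O)c1C(C)=O | intermediate
11 | 1-[2-({(2R,6S)-6-{2-[4-(TBSO)phenyl]ethyl}-5,6-dihydro-2H-pyran-2-yl}oxy)-4-(TBSO)-6-methoxyphenyl]ethanone (cis aryl pseudoglycoside) | COc1cc(O[Si](C)(C)C(C)(C)C)cc(O[C@@H]2C=CC[C@H](CCc3ccc(O[Si](C)(C)C(C)(C)C)cc3)O2)c1C(C)=O | intermediate
12 | 2-acetyl-3-methoxy-5-(TBSO)-6-[(2S,4R)-2-{2-[4-(TBSO)phenyl]ethyl}-3,4-dihydro-2H-pyran-4-yl]cyclohexa-2,4-dien-1-one (ortho-dienone; ring sp3 centre transient, not defined) | COC1=C(C(C)=O)C(=O)C([C@@H]2C[C@H](CCc3ccc(O[Si](C)(C)C(C)(C)C)cc3)OC=C2)C(O[Si](C)(C)C(C)(C)C)=C1 | intermediate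
13 | 1-[3-((2S,4R)-2-{2-[4-(TBSO)phenyl]ethyl}-3,4-dihydro-2H-pyran-4-yl)-4-(TBSO)-2-hydroxy-6-methoxyphenyl]ethanone (arene cis to the chain) | COc1cc(O[Si](C)(C)C(C)(C)C)c([C@@H]2C[C@H](CCc3ccc(O[Si](C)(C)C(C)(C)C)cc3)OC=C2)c(O)c1C(C)=O | intermediate
14 | (4-bromophenoxy)(tert-butyl)dimethylsilane | CC(C)(C)[Si](C)(C)Oc1ccc(Br)cc1 | starting material
15 | 4-(TBSO)phenyllithium | [Li]c1ccc(O[Si](C)(C)C(C)(C)C)cc1 | intermediate
16 | 4-(TBSO)phenylzinc bromide | Br[Zn]c1ccc(O[Si](C)(C)C(C)(C)C)cc1 | intermediate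
17 | 1-[3-((2S,4R,6S)-2-chloro-6-{2-[4-(TBSO)phenyl]ethyl}tetrahydro-2H-pyran-4-yl)-4-(TBSO)-2-hydroxy-6-methoxyphenyl]ethanone (axial chloride) | COc1cc(O[Si](C)(C)C(C)(C)C)c([C@@H]2C[C@H](CCc3ccc(O[Si](C)(C)C(C)(C)C)cc3)O[C@@H](Cl)C2)c(O)c1C(C)=O | intermediate
18 | 1-[3-((2R,4R,6S)-2-[4-(TBSO)phenyl]-6-{2-[4-(TBSO)phenyl]ethyl}tetrahydro-2H-pyran-4-yl)-4-(TBSO)-2-hydroxy-6-methoxyphenyl]ethanone (2,6-trans, 4,6-cis) | COc1cc(O[Si](C)(C)C(C)(C)C)c([C@@H]2C[C@H](CCc3ccc(O[Si](C)(C)C(C)(C)C)cc3)O[C@@H](c3ccc(O[Si](C)(C)C(C)(C)C)cc3)C2)c(O)c1C(C)=O | intermediate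
19 | 4-(TBSO)benzaldehyde | CC(C)(C)[Si](C)(C)Oc1ccc(C=O)cc1 | starting material
20 | 3-hydroxy-1-[3-((2R,4R,6S)-2-[4-(TBSO)phenyl]-6-{2-[4-(TBSO)phenyl]ethyl}tetrahydro-2H-pyran-4-yl)-4-(TBSO)-2-hydroxy-6-methoxyphenyl]-3-[4-(TBSO)phenyl]propan-1-one (both carbinol epimers) | COc1cc(O[Si](C)(C)C(C)(C)C)c([C@@H]2C[C@H](CCc3ccc(O[Si](C)(C)C(C)(C)C)cc3)O[C@@H](c3ccc(O[Si](C)(C)C(C)(C)C)cc3)C2)c(O)c1C(=O)CC(O)c1ccc(O[Si](C)(C)C(C)(C)C)cc1 | intermediate
21 | methanesulfonate of 20 at the benzylic carbinol (both epimers) | COc1cc(O[Si](C)(C)C(C)(C)C)c([C@@H]2C[C@H](CCc3ccc(O[Si](C)(C)C(C)(C)C)cc3)O[C@@H](c3ccc(O[Si](C)(C)C(C)(C)C)cc3)C2)c(O)c1C(=O)CC(OS(C)(=O)=O)c1ccc(O[Si](C)(C)C(C)(C)C)cc1 | intermediate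
22 | (E)-1-[3-((2R,4R,6S)-2-[4-(TBSO)phenyl]-6-{2-[4-(TBSO)phenyl]ethyl}tetrahydro-2H-pyran-4-yl)-4-(TBSO)-2-hydroxy-6-methoxyphenyl]-3-[4-(TBSO)phenyl]prop-2-en-1-one | COc1cc(O[Si](C)(C)C(C)(C)C)c([C@@H]2C[C@H](CCc3ccc(O[Si](C)(C)C(C)(C)C)cc3)O[C@@H](c3ccc(O[Si](C)(C)C(C)(C)C)cc3)C2)c(O)c1C(=O)/C=C/c1ccc(O[Si](C)(C)C(C)(C)C)cc1 | intermediate
23 | CNP0215517.2, (E)-1-[2,4-dihydroxy-3-((2R,4R,6S)-2-(4-hydroxyphenyl)-6-[2-(4-hydroxyphenyl)ethyl]tetrahydro-2H-pyran-4-yl)-6-methoxyphenyl]-3-(4-hydroxyphenyl)prop-2-en-1-one | COc1cc(O)c([C@@H]2C[C@H](CCc3ccc(O)cc3)O[C@@H](c3ccc(O)cc3)C2)c(O)c1C(=O)/C=C/c1ccc(O)cc1 | target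

## Step count and risks

Total step count: 13. Longest linear sequence: 11 steps (steps 1–5, 7, 8, 10–13, from 1 to 23).

**Steps most likely to fail**

1. **Step 8 (aromatic Claisen shift).** At the temperature needed, the aryl acetal may ionise to a phenoxide/allyl-oxocarbenium pair instead of rearranging in concert. That would erode the facial fidelity, return the arene to C2, or divert it through the acetyl-bearing ortho carbon. The neighbouring 4'-silyl ether may also slow bond formation at C3', and thermal elimination of the phenol may compete.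
   - Fallback: the C4–C3' bond is made by an intermolecular, catalyst-controlled Friedel–Crafts conjugate addition instead of a sigmatropic transfer. It sets out from 7 and 10 and comes back to the route at chloride 17 of step 10, and so at 18.
   - Alcohol 7 is opened by Perlin hydrolysis (HgSO4 catalyst, dilute aqueous H2SO4, 1,4-dioxane) to (S,E)-5-hydroxy-7-[4-(TBSO)phenyl]hept-2-enal F1.
   - The iminium ion formed from F1 and (S)-α,α-diphenylprolinol trimethylsilyl ether (20 mol%, with benzoic acid, toluene, rt) is attacked at its β-carbon by C3' of phenol 10, the carbon ortho to the free phenol and para to the methoxy group. The usual shielding model of this catalyst places the arene on the face that makes C4 (R).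
   - The adduct should close through its C6 hydroxyl to 1-[3-((4R,6S)-2-hydroxy-6-{2-[4-(TBSO)phenyl]ethyl}tetrahydro-2H-pyran-4-yl)-4-(TBSO)-2-hydroxy-6-methoxyphenyl]ethanone F2 (anomeric mixture).
   - Anhydrous HCl over MgSO4 in CH2Cl2 then turns F2 into 17, which is arylated with 16 as in step 10.

2. **Step 10 (C2 arylation).** The substitution may be sluggish or poorly face-selective. Hydrogen chloride may strip an aryl silyl ether, promote closure of the free phenol onto C2, or oligomerise the enol ether before the arylzinc is added.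
   - Fallback: the oxocarbenium precursor is changed from a fleeting α-chloro ether to an isolable anomeric sulfone, so that no hydrogen chloride is used and ionisation is triggered only by the zinc reagent. It sets out from 13 and comes back at 18.
   - Benzenesulfinic acid is added across the enol ether of 13 (CH2Cl2, rt) to give 1-[3-((4R,6S)-2-(phenylsulfonyl)-6-{2-[4-(TBSO)phenyl]ethyl}tetrahydro-2H-pyran-4-yl)-4-(TBSO)-2-hydroxy-6-methoxyphenyl]ethanone F3, which can be purified.
   - F3 is treated with 16 (3.5 equiv) and ZnBr2 in THF at rt, the known substitution of 2-sulfonyl cyclic ethers by organozinc reagents through the oxocarbenium ion. The same axial attack should give 18.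

3. **Step 7 (palladium-catalysed O-glycosylation).** The chelated 2'-phenol may capture the allylpalladium intermediate too slowly. Reversible ionisation of the product could then erode the cis preference, and attack at C4 or elimination to a diene could take over.
   - Fallback: the phenol is delivered as part of the leaving group instead of as an external nucleophile. It sets out from 7 and 10 and comes back at 11.
   - Alcohol 7 is treated with 1,1'-carbonyldiimidazole (CH2Cl2, rt) to give (2S,4R)-2-{2-[4-(TBSO)phenyl]ethyl}-3,4-dihydro-2H-pyran-4-yl imidazole-1-carboxylate F4.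
   - F4 is treated with phenol 10 and catalytic DBU (MeCN, rt) to give the mixed carbonate 2-acetyl-5-(TBSO)-3-methoxyphenyl (2S,4R)-2-{2-[4-(TBSO)phenyl]ethyl}-3,4-dihydro-2H-pyran-4-yl carbonate F5.
   - With Pd2(dba)3 and 1,4-bis(diphenylphosphino)butane, F5 should ionise and lose CO2 inside the ion pair (decarboxylative etherification of an allyl aryl carbonate). The phenoxide is released next to the allyl terminus and should give 11 with the same net retention.

## Further compounds

F1 | step 8 | (S,E)-5-hydroxy-7-[4-(TBSO)phenyl]hept-2-enal | O=C/C=C/C[C@H](CCc1ccc(O[Si](C)(C)C(C)(C)C)cc1)O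
F2 | step 8 | 1-[3-((4R,6S)-2-hydroxy-6-{2-[4-(TBSO)phenyl]ethyl}tetrahydro-2H-pyran-4-yl)-4-(TBSO)-2-hydroxy-6-methoxyphenyl]ethanone (anomeric mixture) | COc1cc(O[Si](C)(C)C(C)(C)C)c([C@@H]2C[C@H](CCc3ccc(O[Si](C)(C)C(C)(C)C)cc3)OC(O)C2)c(O)c1C(C)=O
F3 | step 10 | 1-[3-((4R,6S)-2-(phenylsulfonyl)-6-{2-[4-(TBSO)phenyl]ethyl}tetrahydro-2H-pyran-4-yl)-4-(TBSO)-2-hydroxy-6-methoxyphenyl]ethanone (anomeric mixture) | COc1cc(O[Si](C)(C)C(C)(C)C)c([C@@H]2C[C@H](CCc3ccc(O[Si](C)(C)C(C)(C)C)cc3)OC(S(=O)(=O)c3ccccc3)C2)c(O)c1C(C)=O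
F4 | step 7 | (2S,4R)-2-{2-[4-(TBSO)phenyl]ethyl}-3,4-dihydro-2H-pyran-4-yl imidazole-1-carboxylate | O=C(O[C@@H]1C[C@H](CCc2ccc(O[Si](C)(C)C(C)(C)C)cc2)OC=C1)n1ccnc1
F5 | step 7 | 2-acetyl-5-(TBSO)-3-methoxyphenyl (2S,4R)-2-{2-[4-(TBSO)phenyl]ethyl}-3,4-dihydro-2H-pyran-4-yl carbonate | COc1cc(O[Si](C)(C)C(C)(C)C)cc(OC(=O)O[C@@H]2C[C@H](CCc3ccc(O[Si](C)(C)C(C)(C)C)cc3)OC=C2)c1C(C)=O
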